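**Assumption:** the target has no stereocentre and no stereogenic double bond, so it is achiral. No enantiocontrol is needed. The temporary carbinol centres are carried as racemates or diastereomer mixtures and are erased in step 8.

## Retrosynthetic overview
1. Target ⇒ bis-MOM diketone (acid deprotection) ⇒ bis-carbinol (one double oxidation sets both ketones).
2. Aryl–C(carbinol) bond of the 4-methylpentanoyl chain ⇒ directed ortho-lithiation between the two OMOM groups plus 4-methylpentanal. The deoxybenzoin carbonyl is parked as an O-TBS carbinol during this step.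
3. Key bond, ArCH2–C(=O)Ar' ⇒ crossed Claisen condensation of the arylacetate enolate with methyl 4-methoxybenzoate, followed by Krapcho removal of CO2Me.
4. No ring is formed. Both benzene rings are bought, as methyl 3,5-dihydroxyphenylacetate and methyl 4-methoxybenzoate.

## Route

Step 1
Reactants: 1 methyl 2-(3,5-dihydroxyphenyl)acetate
Product: 2 methyl 2-[3,5-bis(methoxymethoxy)phenyl]acetate
Conditions: MOMCl (2.6 equiv), i-Pr2NEt (3 equiv), CH2Cl2, 0 °C → rt
Reagents that add atoms: chloromethyl methyl ether (MOMCl), COCCl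
Why: Williamson-type O-alkylation of both phenols by the reactive α-chloro ether under amine base leaves the ester untouched and installs base-stable, acid-labile groups that later direct the lithiation.

Step 2
Reactants: 2 methyl 2-[3,5-bis(methoxymethoxy)phenyl]acetate; 3 methyl 4-methoxybenzoate
Product: 6 methyl 2-[3,5-bis(methoxymethoxy)phenyl]-3-(4-methoxyphenyl)-3-oxopropanoate (racemic), via ester lithium enolate 4 (not isolated), via keto ester lithium enolate 5 (not isolated)
Conditions: LiN(SiMe3)2 (2.5 equiv), THF, −78 °C, 45 min; 3 (1.3 equiv), −78 °C → rt, 12 h; AcOH quench, 0 °C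
Reagents that add atoms: none
Why: In this crossed Claisen condensation the fully preformed enolate 4 cannot self-condense, non-enolisable 3 can act only as acceptor, and the extra base traps the product as stabilised enolate 5, while the new α-centre is racemic, labile and removed in step 3.

Step 3
Reactants: 6 methyl 2-[3,5-bis(methoxymethoxy)phenyl]-3-(4-methoxyphenyl)-3-oxopropanoate
Product: 7 2-[3,5-bis(methoxymethoxy)phenyl]-1-(4-methoxyphenyl)ethan-1-one
Conditions: LiCl (3 equiv), H2O (3 equiv), DMSO, 130 °C, 3 h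
Reagents that add atoms: none
Why: In this Krapcho dealkoxycarbonylation chloride demethylates the ester and the β-keto carboxylate loses CO2 under near-neutral conditions, which avoids retro-Claisen cleavage and spares the MOM acetals.

Step 4
Reactants: 7 2-[3,5-bis(methoxymethoxy)phenyl]-1-(4-methoxyphenyl)ethan-1-one
Product: 8 2-[3,5-bis(methoxymethoxy)phenyl]-1-(4-methoxyphenyl)ethan-1-ol (racemic)
Conditions: NaBH4 (1.2 equiv), MeOH/THF, 0 °C → rt
Reagents that add atoms: none
Why: Borohydride 1,2-reduction removes the electrophilic carbonyl and its acidic CH2 before organolithium chemistry, and the racemic carbinol centre formed without control is erased in step 8.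

Step 5
Reactants: 8 2-[3,5-bis(methoxymethoxy)phenyl]-1-(4-methoxyphenyl)ethan-1-ol
Product: 9 tert-butyl{2-[3,5-bis(methoxymethoxy)phenyl]-1-(4-methoxyphenyl)ethoxy}dimethylsilane (racemic)
Conditions: TBSCl (1.3 equiv), imidazole (2.5 equiv), DMF, rt
Reagents that add atoms: tert-butyldimethylsilyl chloride (TBSCl), CC(C)(C)[Si](C)(C)Cl
Why: Imidazole-promoted silylation (Corey conditions) of the unhindered secondary alcohol gives an ether that tolerates n-BuLi and is orthogonal to MOM.

Step 6
Reactants: 9 tert-butyl{2-[3,5-bis(methoxymethoxy)phenyl]-1-(4-methoxyphenyl)ethoxy}dimethylsilane; 10 4-methylpentanal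
Product: 12 1-{4-[2-(tert-butyldimethylsilyloxy)-2-(4-methoxyphenyl)ethyl]-2,6-bis(methoxymethoxy)phenyl}-4-methylpentan-1-ol (diastereomer mixture), via aryllithium 11 (not isolated)
Conditions: n-BuLi (1.3 equiv), THF, 0 °C, 1 h; 10 (1.6 equiv), −78 °C → 0 °C; H2O quench
Reagents that add atoms: none
Why: In this directed ortho-metalation the two chelating OMOM groups act together to make the C–H between them the fastest site to lithiate, and 1,2-addition of 11 to the aldehyde gives a carbinol centre formed without control that is erased in step 8.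

Step 7
Reactants: 12 1-{4-[2-(tert-butyldimethylsilyloxy)-2-(4-methoxyphenyl)ethyl]-2,6-bis(methoxymethoxy)phenyl}-4-methylpentan-1-ol
Product: 13 1-{4-[2-hydroxy-2-(4-methoxyphenyl)ethyl]-2,6-bis(methoxymethoxy)phenyl}-4-methylpentan-1-ol (diastereomer mixture)
Conditions: Bu4NF (1.5 equiv), THF, rt
Reagents that add atoms: none
Why: Fluoride-driven desilylation (strong Si–F bond) frees the carbinol selectively, since MOM and methyl ethers are inert to fluoride.

Step 8
Reactants: 13 1-{4-[2-hydroxy-2-(4-methoxyphenyl)ethyl]-2,6-bis(methoxymethoxy)phenyl}-4-methylpentan-1-ol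
Product: 14 1-{4-[2-(4-methoxyphenyl)-2-oxoethyl]-2,6-bis(methoxymethoxy)phenyl}-4-methylpentan-1-one
Conditions: Dess–Martin periodinane (3 equiv), NaHCO3 (10 equiv), CH2Cl2, 0 °C → rt
Reagents that add atoms: none
Why: Buffered Dess–Martin oxidation converts both secondary benzylic alcohols to ketones in one operation at room temperature, keeps the MOM groups intact, and destroys both temporary stereocentres.

Step 9
Reactants: 14 1-{4-[2-(4-methoxyphenyl)-2-oxoethyl]-2,6-bis(methoxymethoxy)phenyl}-4-methylpentan-1-one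
Product: 15 1-{2,6-dihydroxy-4-[2-(4-methoxyphenyl)-2-oxoethyl]phenyl}-4-methylpentan-1-one (target)
Conditions: conc. HCl (cat.), MeOH, 50 °C, 3 h
Reagents that add atoms: none
Why: Acid-catalysed acetal exchange with methanol cleaves both aryl MOM ethers and captures the formaldehyde unit as its dimethyl acetal, while the aryl methyl ether and both ketones are inert.

## Compound list
1 | methyl 2-(3,5-dihydroxyphenyl)acetate | COC(=O)Cc1cc(O)cc(O)c1 | starting material
2 | methyl 2-[3,5-bis(methoxymethoxy)phenyl]acetate | COC(=O)Cc1cc(OCOC)cc(OCOC)c1 | intermediate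
3 | methyl 4-methoxybenzoate | COC(=O)c1ccc(OC)cc1 | starting material
4 | lithium enolate of 2 (not isolated) | [Li]OC(OC)=Cc1cc(OCOC)cc(OCOC)c1 | intermediate
5 | lithium enolate of keto ester 6 (not isolated) | COC(=O)C(c1cc(OCOC)cc(OCOC)c1)=C(O[Li])c1ccc(OC)cc1 | intermediate
6 | methyl 2-[3,5-bis(methoxymethoxy)phenyl]-3-(4-methoxyphenyl)-3-oxopropanoate (racemic) | COC(=O)C(C(=O)c1ccc(OC)cc1)c1cc(OCOC)cc(OCOC)c1 | intermediate
7 | 2-[3,5-bis(methoxymethoxy)phenyl]-1-(4-methoxyphenyl)ethan-1-one | COc1ccc(C(=O)Cc2cc(OCOC)cc(OCOC)c2)cc1 | intermediate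
8 | 2-[3,5-bis(methoxymethoxy)phenyl]-1-(4-methoxyphenyl)ethan-1-ol (racemic) | COc1ccc(C(O)Cc2cc(OCOC)cc(OCOC)c2)cc1 | intermediate
9 | tert-butyl{2-[3,5-bis(methoxymethoxy)phenyl]-1-(4-methoxyphenyl)ethoxy}dimethylsilane (racemic) | COc1ccc(C(Cc2cc(OCOC)cc(OCOC)c2)O[Si](C)(C)C(C)(C)C)cc1 | intermediate
10 | 4-methylpentanal | CC(C)CCC=O | starting material
11 | 4-lithio derivative of 9, lithium between the two OMOM groups (not isolated) | COc1ccc(C(Cc2cc(OCOC)c([Li])c(OCOC)c2)O[Si](C)(C)C(C)(C)C)cc1 | intermediate
12 | 1-{4-[2-(tert-butyldimethylsilyloxy)-2-(4-methoxyphenyl)ethyl]-2,6-bis(methoxymethoxy)phenyl}-4-methylpentan-1-ol (diastereomer mixture) | COc1ccc(C(Cc2cc(OCOC)c(C(O)CCC(C)C)c(OCOC)c2)O[Si](C)(C)C(C)(C)C)cc1 | intermediate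
13 | 1-{4-[2-hydroxy-2-(4-methoxyphenyl)ethyl]-2,6-bis(methoxymethoxy)phenyl}-4-methylpentan-1-ol (diastereomer mixture) | COc1ccc(C(O)Cc2cc(OCOC)c(C(O)CCC(C)C)c(OCOC)c2)cc1 | intermediate
14 | 1-{4-[2-(4-methoxyphenyl)-2-oxoethyl]-2,6-bis(methoxymethoxy)phenyl}-4-methylpentan-1-one | COc1ccc(C(=O)Cc2cc(OCOC)c(C(=O)CCC(C)C)c(OCOC)c2)cc1 | intermediate
15 | 1-{2,6-dihydroxy-4-[2-(4-methoxyphenyl)-2-oxoethyl]phenyl}-4-methylpentan-1-one (achiral) | COc1ccc(C(=O)Cc2cc(O)c(C(=O)CCC(C)C)c(O)c2)cc1 | target

## Summary
Total step count: 9.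
Longest linear sequence: 9 steps (1 → 15).

## Steps most likely to fail

**Step 2 (crossed Claisen).** The electron-rich ester 3 is a sluggish acceptor, so conversion may stall or proton exchange may allow self-condensation. The fallback sets out from 2 and replaces acyl substitution by carbonyl addition followed by oxidation. Enolate 4 is generated as before and quenched at −78 °C with the far more electrophilic 4-methoxybenzaldehyde. This aldol addition gives methyl 2-[3,5-bis(methoxymethoxy)phenyl]-3-hydroxy-3-(4-methoxyphenyl)propanoate F1 as a diastereomer mixture. Buffered Dess–Martin oxidation of the benzylic carbinol then returns to the route at 6.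

**Step 6 (lithiation and aldehyde addition).** The hindered aryllithium 11 may enolise 10 instead of adding to it. The fallback sets out from 9 and reverses the polarity of the bond formation. Aryllithium 11 is trapped with DMF, a non-enolisable and very reliable electrophile, to give 4-[2-(tert-butyldimethylsilyloxy)-2-(4-methoxyphenyl)ethyl]-2,6-bis(methoxymethoxy)benzaldehyde F2. Addition of (CH3)2CHCH2CH2MgBr in THF at 0 °C to this aldehyde returns to the route at 12.

**Step 8 (double oxidation).** The carbinol flanked by two OMOM groups may oxidise slowly while the deoxybenzoin CH2 begins to over-oxidise. The fallback sets out from 9 and never creates the hindered carbinol. 4-Methylpentanoyl chloride, MeNH(OMe)·HCl and Et3N in CH2Cl2 give N-methoxy-N,4-dimethylpentanamide F3. Acylation of aryllithium 11 with this Weinreb amide gives 1-{4-[2-(tert-butyldimethylsilyloxy)-2-(4-methoxyphenyl)ethyl]-2,6-bis(methoxymethoxy)phenyl}-4-methylpentan-1-one F4 directly at the ketone level. Bu4NF then releases 1-{4-[2-hydroxy-2-(4-methoxyphenyl)ethyl]-2,6-bis(methoxymethoxy)phenyl}-4-methylpentan-1-one F5. A single oxidation of the unhindered carbinol with 1.2 equiv of oxidant (Swern or Dess–Martin) returns to the route at 14.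

## Further compounds
F1 | step 2 | methyl 2-[3,5-bis(methoxymethoxy)phenyl]-3-hydroxy-3-(4-methoxyphenyl)propanoate (diastereomer mixture) | COC(=O)C(C(O)c1ccc(OC)cc1)c1cc(OCOC)cc(OCOC)c1
F2 | step 6 | 4-[2-(tert-butyldimethylsilyloxy)-2-(4-methoxyphenyl)ethyl]-2,6-bis(methoxymethoxy)benzaldehyde (racemic) | COc1ccc(C(Cc2cc(OCOC)c(C=O)c(OCOC)c2)O[Si](C)(C)C(C)(C)C)cc1
F3 | step 8 | N-methoxy-N,4-dimethylpentanamide | CC(C)CCC(=O)N(C)OC
F4 | step 8 | 1-{4-[2-(tert-butyldimethylsilyloxy)-2-(4-methoxyphenyl)ethyl]-2,6-bis(methoxymethoxy)phenyl}-4-methylpentan-1-one (racemic) | COc1ccc(C(Cc2cc(OCOC)c(C(=O)CCC(C)C)c(OCOC)c2)O[Si](C)(C)C(C)(C)C)cc1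
F5 | step 8 | 1-{4-[2-hydroxy-2-(4-methoxyphenyl)ethyl]-2,6-bis(methoxymethoxy)phenyl}-4-methylpentan-1-one (racemic) | COc1ccc(C(O)Cc2cc(OCOC)c(C(=O)CCC(C)C)c(OCOC)c2)cc1
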